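- Per hour and per unit of catalyst charged is the unit I reckon in: the pace is the target made, c(starting material) times the fraction read, divided by c(free catalyst) and by the time since the start, which is the average turnover frequency.

in all of them: starting material 0.10 M

|  | reagent | free catalyst | temperature | remark | time |
|---|---|---|---|---|---|
| violet | 0.050 M | 1.5 mM | 68 °C | run made earlier |  |
| grey | 0.050 M | 3.4 mM | 84 °C | run made earlier |  |
| teal | 0.025 M | 2.3 mM | 68 °C | run made earlier |  |
| north-west | 0.0500 M | 2.3 mM | 90 °C |  | 15 h |
| west | 0.0500 M | 2.3 mM | 60 °C |  | 15 h |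

| run | time / h | target / % |
|---|---|---|
| violet | 4.00 | 0.6 |
| violet | 8.00 | 1.9 |
| violet | 25.0 | 5.7 |
| violet | 60.0 | 14.3 |
| grey | 2.50 | 5.7 |
| grey | 6.00 | 13.7 |
| grey | 12.0 | 25.7 |
| grey | 20.0 | 37.2 |
| teal | 15.0 | 4.9 |
| teal | 30.0 | 9.9 |
| teal | 40.0 | 13.0 |
| teal | 60.0 | 17.1 |

(scatter of a reading: 0.3 percentage points)

- the flask that ends with the higher amount of target, in percent of the starting material charged, or "neither" when 2 percentage points or less lies between them (north-west / west / neither)
- final target, as a percentage of the starting material charged, in north-west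
- final target, as a percentage of the starting material charged, in west



- The violet run at 68 °C reads 0.152 h⁻¹ at 25.0 h, and the teal run, at the same temperature with half the reagent and other catalyst, reads 0.142 h⁻¹, so I carry the pace across catalyst amounts.
- The grey run at 84 °C reads 0.547 h⁻¹ at 20.0 h, later than the asked time, and this grey pace is what I carry, higher than violet's.
- I turn the question round. North-west and west share charges and time, so for "neither" their paces must lie within 0.0580 h⁻¹ of each other.
- Between 68 °C and 84 °C the pace already rises by 6.81 times that gap, and the two flasks stand outside that interval, at 90 °C and 60 °C. For west to draw level, the paces at 90 °C and 60 °C must lie within that gap, against the rise read from violet to grey.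
- My own reckoning gives rough estimates, not bounds: at the grey pace north-west reaches 18.9%, and at the violet pace, read at a warmer temperature than west's, west reaches 5.24%, so I expect north-west above the first figure and west below the second.
- The forecast names north-west, with 32% (26% to 38%) for north-west and 2.5% (1.8% to 3.3%) for west, on the ground that the rate is “roughly first order in catalyst and nearly zero order in reagent”.
- The flasks give north-west as the higher one, with 29.9% in north-west and 2.38% in west, each inside the forecast's range.

    reagent + free catalyst ⇌ catalyst intermediate A (K = 88.0 L mol⁻¹, k = 0.0730 L mol⁻¹ s⁻¹, Ea = 80.0 kJ mol⁻¹, ΔH = −62.0 kJ mol⁻¹)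
    catalyst intermediate A ⇌ catalyst intermediate B (K = 0.760, k = 0.00430 s⁻¹, Ea = 94.0 kJ mol⁻¹, ΔH = −61.0 kJ mol⁻¹)
    starting material + catalyst intermediate B → catalyst intermediate C (k = 0.0310 L mol⁻¹ s⁻¹, Ea = 55.0 kJ mol⁻¹)
    catalyst intermediate C ⇌ free catalyst + target (K = 6.80 M, k = 6.40 × 10⁻⁴ s⁻¹, Ea = 104 kJ mol⁻¹, ΔH = 9.00 kJ mol⁻¹)
    free catalyst ⇌ dormant form (K = 0.510, k = 7.80 × 10⁻⁵ s⁻¹, Ea = 120 kJ mol⁻¹, ΔH = −22.0 kJ mol⁻¹)
    target → over-reaction product (k = 5.50 × 10⁻⁸ s⁻¹, Ea = 125 kJ mol⁻¹)
    starting material + target → side product (k = 3.50 × 10⁻⁵ L mol⁻¹ s⁻¹, Ea = 72.0 kJ mol⁻¹)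
    (constants at 90 °C)

- As paces, north-west made 0.866 h⁻¹, above the grey pace, and west made 0.0689 h⁻¹, a gap of 0.797 h⁻¹ against the 0.0580 h⁻¹ a tie allows. At the asked time in north-west, starting material goes 6.7 times faster into catalyst intermediate C than into side product, and 65% of it is still unbound. In the neighbour flask, north-west with 5.7 × 10⁻⁴ M of free catalyst, the grey pace gives an estimate of 4.68%, and that flask holds 8.46% of target.

Readings and results are calculated with made-up constants; the scatter is artificial.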